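The earlier runs and the new flask are simulated with made-up constants.

A ratio of two gains, crystals over target, was what I wanted from these runs, so that time would drop out of it.

| setting | autumn | winter | flask |
|---|---|---|---|
| substrate | 0.010 M | 0.010 M | 0.010 M |
| reagent in the second phase | 1 equiv | 2 equiv | 1.00 equiv |
| remark | the very flask that is asked about, followed so far | run made earlier |  |
| time |  |  | 2.0 min |
| volume of the second phase over the first |  |  | 0.50 |

| run | time / s | target / % | crystals / % |
|---|---|---|---|
| autumn | 10.0 | 1.1 | 0 |
| autumn | 12.0 | 1.0 | 0.9 |
| autumn | 20.0 | 1.4 | 0 |
| autumn | 40.0 | 4.6 | 1.4 |
| winter | 10.0 | 2.2 | 0.7 |
| winter | 25.0 | 4.3 | 0.5 |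
| winter | 40.0 | 7.3 | 1.5 |
| winter | 60.0 | 15.4 | 6.3 |
| winter | 90.0 | 23.6 | 15.4 |
| winter | 120 | 31.1 | 23.1 |

(standard deviation of a reading: 1 percentage point)

- what is said of target includes product in the second phase and crystals
- in the second phase: reagent in the second phase, product in the second phase; everything else is in the first
- charges count per volume of the first phase; a concentration in a rate is the amount of a species over the volume of its own phase; every rate counts per litre of the first phase
- crystals is a solid; its amount is given per volume of the solution
- the numbers in the tables scatter with a standard deviation of 1 percentage point
- candidate steps: substrate + reagent in the reaction phase -> target; target <-> product in the second phase; crystals <-> target; reagent in the reaction phase <-> reagent in the second phase; target -> decomposed product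
- the earlier runs hold the two phases in the same ratio of volumes as the flask asked about

- the target and product in the second phase and crystals together standing at 2.0 min, as a percentage of the substrate charged
- concentration of target in solution at 2.0 min, in percent of saturation

In the winter run, between 60.0 s and 120 s, crystals gained 17 percentage points while target, all its forms counted, gained 16 points. Their quotient, 1.07, I called the fall-out ratio: crystals gained per target gained. It is a reading, and it stands near one, so I took new target past a certain level to end up as crystals. That level, target less crystals at winter's last reading, was 8 points.

Next I needed the autumn total at the asked time. The autumn flask holds half of winter's reagent, so I halved winter's reading at the same time and got 15.5%. The ratio then put crystals at 8.08%.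

The weak link was that halving. At 40.0 s the autumn reading over the winter one gives 0.630, but a scatter of 1 point on a reading of 4.6% still covers one half, so I kept it.

The forecast, reckoned its own way, gave 15.5% (12.5% to 19%) and 102% of saturation (92% to 115%), with crystals “holding the solution at or just above saturation”.

The flask gave 16.5% and 110% of saturation, 8 points above the forecast.

    substrate + reagent in the reaction phase → target (k = 0.350 /M/s)
    target ⇌ product in the second phase, rate k2*([target] - [product in the second phase]/K2) per volume of the first phase (partition coefficient = 1.30, kL = 0.0500 /s)
    crystals ⇌ target, rate k3*(cs3 - [target]) while solid is left; crystals form when [target] > cs3 (solubility = 0.400 mM, k = 0.360 /s)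
    reagent in the reaction phase ⇌ reagent in the second phase, rate k4*([reagent in the reaction phase] - [reagent in the second phase]/K4) per volume of the first phase (partition coefficient = 0.790, kL = 0.00940 /s)
    target → decomposed product (k = 0.00410 /s)

Between 1.00 min and 2.00 min the autumn flask's fall-out ratio was 0.924, against 1.07 in winter, and its dissolved target went from 107% of saturation to 110%, a level standing above saturation (supersaturation). The total of the autumn flask was held down in part by the falling level of reagent in the second phase, together with the time allowed: with that level kept up the same flask stands at 30.2%, and left until 20.0 min it stands at 54.6%. Read on to 5.0 min, the same flask gained 1.02 of crystals per target gained since 2.00 min, with crystals at 28.1%.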